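## Structural features

Xenocockiamide C is built on one saturated six-membered ring, a piperazine. Its nitrogens N1 and N4 each carry an (E)-cinnamoyl group and its carbons C2 and C5 each carry a benzyl group; none of the four phenyl rings is fused to the core. C2 and C5 are both S, so the benzyl groups are cis and the molecule has a C2 axis through the ring centre; the diastereomer to exclude is the meso trans isomer (2R,5S). The stereocentres are not neighbours: they sit 1,4 across the ring, each between an acylated nitrogen and a ring CH2 (C3 or C6). In the piperazine they are α to amide nitrogen and not to a carbonyl, so they are configurationally robust, whereas at the diketopiperazine stage they are α to a lactam carbonyl and can epimerise. The fragile groups are the two tertiary α,β-unsaturated amides: they are Michael acceptors, are reduced by hydrides and by hydrogenation, and can lose E geometry in light, so they must come after every reduction. The real difficulty is therefore securing the cis-(2S,5S) core free of its diastereomer and attaching two identical unsaturated arms cleanly. The key step exploits the fact that each arm ends in a bond between the β-carbon of an N-acryloyl unit and a phenyl ring, and that the arms on N1 and N4 are symmetry-equivalent, so both Cβ–phenyl bonds can be made in one operation.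

## Logic of the disconnections

**12 to 9 and 10.** The two Cβ–C(aryl) bonds of the cinnamoyl arms are cut. They are the only skeletal bonds outside the chiral core that can be cut symmetrically without touching C2 or C5. The cut removes twelve carbons and both alkene geometries and leaves a C2-symmetric bis-acceptor, onto which any aryl group could be placed last. The forward step must arylate both arms at the β-carbon only, give E geometry twice, go to completion through the mono-arylated stage 11 without a second arylation or oligomerisation, and leave the ring stereocentres alone.

**9 to 6 and 7.** The two amide N–C(O) bonds are cut. This exposes a diamine whose two nitrogens are homotopic, so no protecting group or differentiation is needed. The forward step must acylate both nitrogens fully, passing through 8, while the free amine still present is kept from adding in conjugate fashion to the acrylamide already formed.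

**6 to 4.** The two ring methylenes C3 and C6 are taken back to lactam carbonyls. No skeletal bond is cut, but the piperazine becomes a cyclic dipeptide, a compound class that is easy to assemble and to purify by crystallisation. The forward step must reduce both lactams completely, through 5, without ring cleavage and without epimerisation.

**4 to 1.** Both lactam N–C(O) bonds are cut, giving two identical amino ester halves. Both stereocentres are then bought rather than made. The forward step must join two molecules head to tail, through 2 and 3, and close the ring without disturbing the α-centres.

## Other disconnections considered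

Alternative 1: The cut is at N1–C2 and N4–C5 together with both C–H bonds at the stereocentres. In the forward key step two molecules of aminoketone A1 (1-amino-3-phenylpropan-2-one) condense head to tail to the bis-imine A2 (3,6-dibenzyl-2,5-dihydropyrazine). An (S)-selective, NADPH-dependent imine reductase with cofactor recycling then reduces both C=N bonds in the same pot to A3, which is identical with 6.
- In its favour: the ring and both stereocentres arise in one pot from achiral material, either enantiomer is open by choice of enzyme, and the C2 symmetry is used in ring construction itself. On convergence and atom economy of the core this is better than the chosen plan.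
- Against it here: A2 is prone to oxidative aromatisation and to imine-to-enamine tautomerisation into conjugation with phenyl. The enzyme must accept a bulky bis-benzyl substrate and deliver hydride with the same sense at both imines, or the meso trans piperazine results. A1 as a free base self-condenses and must be released from a salt at controlled pH.
- Comparison: mechanistically this is condensation plus enzymatic hydride transfer, with configuration resting on catalyst control, where the chosen plan takes both centres from the chiral pool with no selectivity question. Structurally it addresses the ring and not the arms, so it complements the chosen plan: A3 could replace steps 1 and 2 while steps 3 and 4 stay. On step economy it is about equal (A1, key step, then N-acylation) if A1 is bought, and longer if A1 must be made.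

Alternative 2: The cut is at N4–C5 and N1–C6, numbering so that Boc sits on N1 and the existing benzyl on C2. In the forward key step diamine A4 (tert-butyl N-[(2S)-1-phenyl-3-(tosylamino)propan-2-yl]carbamate) reacts with carbonate A5 (tert-butyl 3-phenylprop-2-yn-1-yl carbonate) under zerovalent palladium generated from Pd2(dba)3 and a bisphosphine. Decarboxylation gives an allenylpalladium species; the more acidic sulfonamide nitrogen attacks its central carbon, and the carbamate nitrogen closes the ring at the CH2 terminus of the resulting π-allylpalladium. The product is the benzylidene piperazine A6.
- In its favour: the ring is built in one step from two different halves with the nitrogens already differentiated, and regiochemistry follows from the acidity difference of the two N–H groups. For congeners with two different C-substituents or two different N-acyl groups this is better than the chosen plan, which is tied to symmetric products.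
- Against it here: the C5 stereocentre is not set in the key step. It would have to come from a later face-selective hydrogenation of the ene-sulfonamide, steered only by the remote C2 benzyl group, and that hydrogenation must precede any cinnamoyl group. Reductive removal of the tosyl group, Boc removal and double N-cinnamoylation follow, and A4 needs about four steps from the amino acid that supplies 1.
- Comparison: the catalytic palladium manifold is as mild as that of the chosen key step, so on that point the two are equal. On structure it spends effort differentiating two nitrogens that the symmetric target does not require. On step economy it is clearly longer, about nine steps against four.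

Alternative 3: The cut is at C5–C6, the ring C–C bond next to the new stereocentre, numbering so that Boc sits on N1. In the forward key step stannyl amine A7 (tert-butyl N-[(2S)-1-amino-3-phenylpropan-2-yl]-N-[(tributylstannyl)methyl]carbamate) is condensed with phenylacetaldehyde A8 to imine A9. Cu(OTf)2 oxidises the C–Sn bond to an α-carbamoyl methyl radical, which adds 6-endo to the imine carbon; the nitrogen-centred species is then reduced to N–H, giving A10 (tert-butyl (2S,5S)-2,5-dibenzylpiperazine-1-carboxylate).
- In its favour: a ring C–C bond is made, one stereocentre comes from the chiral pool, and A10 emerges with N1 protected and N4 free. For mono-acylated or unsymmetrically acylated analogues that differentiation is better than anything the chosen plan offers.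
- Against it here: A9 derives from an enolisable aldehyde and should tautomerise easily to a styrene-conjugated enamine or self-condense. The new C5 centre must come out cis to C2, and a chair-like transition state, with the carbamate pushing the C2 benzyl group axial, does not obviously guarantee that. The step also needs stoichiometric tin and Cu(OTf)2, and A7 requires about four to five steps.
- Comparison: mechanistically it is a radical cyclisation under substrate control of one new centre, against a polar palladium cycle that creates no stereocentre. On robustness of the mechanism toward the functional groups present the two are about equal, since neither threatens the existing centre. On step economy it is longer, about eight steps after Boc removal and double N-cinnamoylation, and it gives up late-stage variation of the aryl groups.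

Key step: step 4

Remarks on the chemistry:
- Numbering: every piperazine here is numbered N1–C2(benzyl)–C3H2–N4–C5(benzyl)–C6H2, including those of the alternatives.
- Structure check: C2 and C5 are S in 6, 9 and 12. Compound 4 from two L-phenylalanine units maps onto this configuration because changing C=O to CH2 leaves the priority order N > CH2N > CH2Ph > H unchanged. No structure needed correction.
- Precursor design: 9 is kept as the bare bis-acrylamide, since it has no N–H or O–H to protect. It is a double Michael acceptor and polymerisable, so it would be made cold under biphasic conditions, stabilised with a trace of BHT and used promptly.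
- Assumption: 1, 7, 10 and all reagents named are commercial.

## Steps

Step 1
Reactants: 1 L-phenylalanine methyl ester hydrochloride (two molecules per molecule of product)
Product: 4 (3S,6S)-3,6-dibenzylpiperazine-2,5-dione [cyclo(L-Phe-L-Phe)], via L-phenylalanine methyl ester free base 2 (not isolated), via methyl L-phenylalanyl-L-phenylalaninate 3 (not isolated)
Conditions: sat. aq. NaHCO3, CH2Cl2, rt, concentrate; then toluene (about 1 M), AcOH (10 mol %), reflux, 24–48 h; filter, recrystallise
Reagents that add atoms: none
Why: Amino ester cyclodimerisation by two thermal ester aminolyses: the amine of one molecule of 2 attacks the ester of another to give 3, whose cis-amide rotamer closes by a 6-exo-trig intramolecular aminolysis, with AcOH acting as proton shuttle. No stereocentre is made; both come from L-phenylalanine, and the absence of strong base should keep α-epimerisation low. Sparingly soluble 4 should crystallise from the hot toluene, and one recrystallisation would remove any trans (3R,6S) diastereomer.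

Step 2
Reactants: 4 (3S,6S)-3,6-dibenzylpiperazine-2,5-dione
Product: 6 (2S,5S)-2,5-dibenzylpiperazine, via (3S,6S)-3,6-dibenzylpiperazin-2-one 5 (not isolated)
Conditions: LiAlH4 (6 equiv), THF, reflux, 24–48 h (4 added as a solid in portions); then H2O, 15% aq. NaOH, H2O at 0 °C, filter
Reagents that add atoms: none
Why: Exhaustive LiAlH4 reduction of a secondary lactam to the amine: hydride adds to the carbonyl of the N-metallated lactam, the O-aluminated hemiaminal collapses to an iminium or imine, and a second hydride gives the CH2 group, first at one carbonyl (5) and then at the other. The stereocentres are kept because the amidate formed on N–H deprotonation does not enolise and the product carbons are no longer α to a carbonyl. Reduction of cis-diketopiperazines is the standard access to enantiopure cis-2,5-disubstituted piperazines.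

Step 3
Reactants: 6 (2S,5S)-2,5-dibenzylpiperazine; 7 acryloyl chloride (2.3 equiv)
Product: 9 1,1'-[(2S,5S)-2,5-dibenzylpiperazine-1,4-diyl]bis(prop-2-en-1-one), via 1-[(2S,5S)-2,5-dibenzylpiperazin-1-yl]prop-2-en-1-one 8 (not isolated)
Conditions: sat. aq. NaHCO3/CH2Cl2 (1:1), 0 °C, 1 h; BHT (trace) added before concentration below 30 °C
Reagents that add atoms: none
Why: Schotten–Baumann N-acylation of both secondary amines by the acid chloride; at 0 °C acyl transfer is much faster than conjugate addition of the α-branched amine to an acrylamide, and bicarbonate in the water phase takes up HCl so that neither nitrogen is parked as its salt. The two nitrogens are homotopic, so no differentiation is needed, and no stereocentre is touched.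

Step 4
Reactants: 9 1,1'-[(2S,5S)-2,5-dibenzylpiperazine-1,4-diyl]bis(prop-2-en-1-one); 10 iodobenzene (2.4 equiv)
Product: 12 xenocockiamide C [(2E,2'E)-1,1'-[(2S,5S)-2,5-dibenzylpiperazine-1,4-diyl]bis(3-phenylprop-2-en-1-one)], via (2E)-1-[(2S,5S)-4-acryloyl-2,5-dibenzylpiperazin-1-yl]-3-phenylprop-2-en-1-one 11 (not isolated)
Conditions: Pd(OAc)2 (5 mol %), n-Bu4NCl (2 equiv), NaHCO3 (5 equiv), BHT (1 mol %), DMF, 80 °C, N2
Reagents that add atoms: none
Why: This is a Mizoroki–Heck reaction run on both arms: Pd(OAc)2 is reduced in situ to zerovalent palladium, which inserts into the C–I bond of 10; the resulting phenyl complex of divalent palladium binds an acrylamide alkene of 9 and adds syn across it with phenyl going to the unsubstituted β-carbon, and bond rotation followed by syn β-hydride elimination releases the (E)-cinnamamide while NaHCO3 takes up HI and returns zerovalent palladium. The closest known reaction type is the Heck arylation of N,N-disubstituted acrylamides with aryl iodides under ligand-free conditions with a tetraalkylammonium salt. No ring is closed and no stereocentre is created; the only new stereo-elements are the two alkene geometries, which should be E because the elimination transition state places phenyl and the carboxamide anti. β-Regioselectivity is secured by the polarisation of the acrylamide and by the terminal carbon carrying no substituent. The two arms sit on opposite ring nitrogens and react independently, so mono-arylated 11 simply re-enters the cycle. Chemoselectivity rests on the substrate having no other aryl halide, N–H or alkene, and C2 and C5, being α to amide nitrogen and not to a carbonyl, are not acidic enough to be touched by bicarbonate. Only a slight excess of 10 and a trace of BHT are used, to guard against a second arylation at the cinnamamide β-carbon and against radical polymerisation of 9.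

## Compound list

1 | L-phenylalanine methyl ester hydrochloride | Cl.COC(=O)[C@@H](N)Cc1ccccc1 | starting material
2 | L-phenylalanine methyl ester (free base) | COC(=O)[C@@H](N)Cc1ccccc1 | intermediate
3 | methyl L-phenylalanyl-L-phenylalaninate | N[C@@H](Cc1ccccc1)C(=O)N[C@@H](Cc1ccccc1)C(=O)OC | intermediate
4 | (3S,6S)-3,6-dibenzylpiperazine-2,5-dione, cyclo(L-Phe-L-Phe) | O=C1N[C@@H](Cc2ccccc2)C(=O)N[C@H]1Cc1ccccc1 | intermediate
5 | (3S,6S)-3,6-dibenzylpiperazin-2-one (present in the flask as its aluminium-bound form) | O=C1N[C@@H](Cc2ccccc2)CN[C@H]1Cc1ccccc1 | intermediate
6 | (2S,5S)-2,5-dibenzylpiperazine | N1C[C@H](Cc2ccccc2)NC[C@@H]1Cc1ccccc1 | intermediate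
7 | acryloyl chloride | C=CC(=O)Cl | starting material
8 | 1-[(2S,5S)-2,5-dibenzylpiperazin-1-yl]prop-2-en-1-one | C=CC(=O)N1C[C@H](Cc2ccccc2)NC[C@@H]1Cc1ccccc1 | intermediate
9 | 1,1'-[(2S,5S)-2,5-dibenzylpiperazine-1,4-diyl]bis(prop-2-en-1-one) | C=CC(=O)N1C[C@H](Cc2ccccc2)N(C(=O)C=C)C[C@@H]1Cc1ccccc1 | intermediate
10 | iodobenzene | Ic1ccccc1 | starting material
11 | (2E)-1-[(2S,5S)-4-acryloyl-2,5-dibenzylpiperazin-1-yl]-3-phenylprop-2-en-1-one | C=CC(=O)N1C[C@H](Cc2ccccc2)N(C(=O)/C=C/c2ccccc2)C[C@@H]1Cc1ccccc1 | intermediate
12 | xenocockiamide C, (2E,2'E)-1,1'-[(2S,5S)-2,5-dibenzylpiperazine-1,4-diyl]bis(3-phenylprop-2-en-1-one) | O=C(/C=C/c1ccccc1)N1C[C@H](Cc2ccccc2)N(C(=O)/C=C/c2ccccc2)C[C@@H]1Cc1ccccc1 | target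

## Step count and risk

Total step count: 4. Longest linear sequence: 4 steps (1 to 12).

**Step 4 (key step).** What may go wrong: the catalyst may deposit as palladium metal before the second arm has reacted, leaving the reaction stalled at the mono-arylated stage; the cinnamamide already formed may be arylated a second time at its β-carbon; or the bis-acrylamide may oligomerise at 80 °C. All three follow from asking one substrate to undergo two intermolecular couplings while carrying two polymerisable acceptors. Fallback: set out from 6 and acylate both nitrogens directly with (E)-cinnamoyl chloride (2.3 equiv, sat. aq. NaHCO3/CH2Cl2, 0 °C), which arrives at 12 with the alkene geometry bought rather than made. No new compound is made on the way (F0).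

**Step 1.** What may go wrong: partial epimerisation at the α-carbon during prolonged heating, so that the trans diastereomer co-crystallises; or linear oligoamide formation competing with ring closure when the amino ester is concentrated. Fallback: set out from 1 and build the dipeptide stepwise. Compound 1 would be acylated with commercial N-Boc-L-phenylalanine N-hydroxysuccinimide ester (NaHCO3, THF/H2O, rt) to give methyl N-(tert-butoxycarbonyl)-L-phenylalanyl-L-phenylalaninate F1. HCO2H at rt would remove the Boc group, leaving 3 as its formate, and heating in sec-BuOH/toluene would close the ring. The sequence comes back at 4, with the intermolecular amide bond made under mild activated-ester conditions.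

**Step 2.** What may go wrong: the very low solubility of the diketopiperazine in THF may stall reduction at the half-reduced stage, or forcing conditions may cleave a ring C–N bond of the hemiaminal intermediate to give open-chain amino alcohols. Fallback: set out from 1 and avoid the diketopiperazine. Compound 1 would be free-based to 2 (aq. NaHCO3) and joined to commercial N-Boc-L-phenylalaninal by reductive amination (NaBH(OAc)3, ClCH2CH2Cl, rt) to give methyl N-[(2S)-2-[(tert-butoxycarbonyl)amino]-3-phenylpropyl]-L-phenylalaninate F2. TFA in CH2Cl2 would give methyl N-[(2S)-2-amino-3-phenylpropyl]-L-phenylalaninate F3, which on neutralisation and warming in methanol lactamises to 5, here isolated. Compound 5 has one carbonyl and a basic nitrogen and should be far more soluble; LiAlH4 in THF would reduce it, and the sequence comes back at 6.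

**Step 3.** What may go wrong: conjugate addition of not-yet-acylated amine (6 or 8) to acrylamide already formed, giving oligomers, or polymerisation of the product on concentration. Fallback: set out from 6 with a masked acrylamide. Acylation with 3-chloropropanoyl chloride (sat. aq. NaHCO3/CH2Cl2, 0 °C) would give 1,1'-[(2S,5S)-2,5-dibenzylpiperazine-1,4-diyl]bis(3-chloropropan-1-one) F4, which has no Michael acceptor while free amine is present. Et3N in MeCN at 60 °C would then eliminate HCl from both arms, and the sequence comes back at 9.

## Further compounds

F0 | step 4 | none | none
F1 | step 1 | methyl N-(tert-butoxycarbonyl)-L-phenylalanyl-L-phenylalaninate | CC(C)(C)OC(=O)N[C@@H](Cc1ccccc1)C(=O)N[C@@H](Cc1ccccc1)C(=O)OC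
F2 | step 2 | methyl N-[(2S)-2-[(tert-butoxycarbonyl)amino]-3-phenylpropyl]-L-phenylalaninate | CC(C)(C)OC(=O)N[C@@H](Cc1ccccc1)CN[C@@H](Cc1ccccc1)C(=O)OC
F3 | step 2 | methyl N-[(2S)-2-amino-3-phenylpropyl]-L-phenylalaninate | N[C@@H](Cc1ccccc1)CN[C@@H](Cc1ccccc1)C(=O)OC
F4 | step 3 | 1,1'-[(2S,5S)-2,5-dibenzylpiperazine-1,4-diyl]bis(3-chloropropan-1-one) | O=C(CCCl)N1C[C@H](Cc2ccccc2)N(C(=O)CCCl)C[C@@H]1Cc1ccccc1
A1 | alternative 1 | 1-amino-3-phenylpropan-2-one | NCC(=O)Cc1ccccc1
A2 | alternative 1 | 3,6-dibenzyl-2,5-dihydropyrazine | C1C(Cc2ccccc2)=NCC(Cc2ccccc2)=N1
A3 | alternative 1 | (2S,5S)-2,5-dibenzylpiperazine (identical with 6) | N1C[C@H](Cc2ccccc2)NC[C@@H]1Cc1ccccc1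
A4 | alternative 2 | tert-butyl N-[(2S)-1-phenyl-3-(tosylamino)propan-2-yl]carbamate | CC(C)(C)OC(=O)N[C@@H](Cc1ccccc1)CNS(=O)(=O)c1ccc(C)cc1
A5 | alternative 2 | tert-butyl 3-phenylprop-2-yn-1-yl carbonate | CC(C)(C)OC(=O)OCC#Cc1ccccc1
A6 | alternative 2 | tert-butyl (2S,5Z)-2-benzyl-5-benzylidene-4-tosylpiperazine-1-carboxylate | CC(C)(C)OC(=O)N1C/C(=C/c2ccccc2)N(S(=O)(=O)c2ccc(C)cc2)C[C@@H]1Cc1ccccc1
A7 | alternative 3 | tert-butyl N-[(2S)-1-amino-3-phenylpropan-2-yl]-N-[(tributylstannyl)methyl]carbamate | CCCC[Sn](CCCC)(CCCC)CN(C(=O)OC(C)(C)C)[C@@H](Cc1ccccc1)CN
A8 | alternative 3 | phenylacetaldehyde | O=CCc1ccccc1
A9 | alternative 3 | tert-butyl N-[(2S)-1-phenyl-3-[(E)-(2-phenylethylidene)amino]propan-2-yl]-N-[(tributylstannyl)methyl]carbamate | CCCC[Sn](CCCC)(CCCC)CN(C(=O)OC(C)(C)C)[C@@H](Cc1ccccc1)C/N=C/Cc1ccccc1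
A10 | alternative 3 | tert-butyl (2S,5S)-2,5-dibenzylpiperazine-1-carboxylate | O=C(OC(C)(C)C)N1C[C@H](Cc2ccccc2)NC[C@@H]1Cc1ccccc1
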